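**Retrosynthetic overview**

1. The target is (2S)-7-hydroxy-4'-methoxy-6,8-diprenylflavanone. The strategy rests on the C3–C4 bond of the pyranone ring (ring C): it joins the C4 carbonyl carbon to the C3 methylene beside the C2 stereocentre, so it can be read as the C3=C4 alkene of a cyclic 4-silyloxy-2H-chromene.
2. Last disconnection: both O–Si bonds (C4 enol ether, C7 aryl ether) are cut with buffered fluoride, giving the ketone and the phenol.
3. Key disconnection: C3=C4 by ring-closing metathesis between the vinyl group on C2 and a 1-silyloxyvinyl group on C4a, with loss of ethylene.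
4. O1–C2 comes from an iridium-catalysed asymmetric allylic etherification of a 2-hydroxyacetophenone with a 4-methoxycinnamyl carbonate, which sets C2. The arene comes from 2,4-dihydroxyacetophenone by double C-prenylation and 4-O-silylation.
5. Ring order: rings A and B are bought as arenes; the pyran ring C is the only ring formed, in step 6.

Key step: step 6

Assumption: the (Sa,Sc,Sc)-phosphoramidite ligand [O,O'-(S)-1,1'-binaphthyl-2,2'-diyl N,N-bis((S)-1-phenylethyl)phosphoramidite] is taken to give the (S)-1-arylallyl aryl ether; if the first run shows the opposite sense, the mirror-image ligand is used.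

**Route**

Step 1
Reactants: 1 2,4-dihydroxyacetophenone; 2 prenyl bromide
Product: 3 1-[2,4-dihydroxy-3,5-bis(3-methylbut-2-en-1-yl)phenyl]ethan-1-one
Conditions: 2 (2.6 equiv), 10% aq KOH, 0 °C → rt; chromatography
Reagents that add atoms: none
Why: Nuclear C-prenylation of the resorcinol-type dianion in water, where hydrogen bonding to the phenoxide oxygens suppresses O-alkylation and the only nucleophilic ring carbons are C3 (between the two oxygens) and C5 (ortho to the 4-oxide, para to the 2-oxide), so with excess bromide the 3,5-di-C-prenyl ketone should be the main doubly alkylated product, separable from mono-C- and O-prenylated material at the cost of modest efficiency.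

Step 2
Reactants: 3 1-[2,4-dihydroxy-3,5-bis(3-methylbut-2-en-1-yl)phenyl]ethan-1-one
Product: 4 1-[4-(tert-butyldimethylsilyloxy)-2-hydroxy-3,5-bis(3-methylbut-2-en-1-yl)phenyl]ethan-1-one
Conditions: TBSCl (1.1 equiv), imidazole, DMF, 0 °C → rt
Reagents that add atoms: tert-butyldimethylsilyl chloride, CC(C)(C)[Si](C)(C)Cl
Why: Chemoselective O-silylation, since the 2-hydroxyl is held in a six-membered hydrogen bond to the acetyl oxygen while the more acidic 4-hydroxyl (para to the acyl group) is free, so only O4 should be silylated, giving an aryl silyl ether shielded by two ortho prenyl groups.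

Step 3
Reactants: 5 (E)-4-methoxycinnamyl alcohol
Product: 6 tert-butyl (E)-3-(4-methoxyphenyl)prop-2-en-1-yl carbonate
Conditions: Boc2O, n-Bu4NHSO4 (cat.), 30% aq NaOH, CH2Cl2, 0 °C → rt
Reagents that add atoms: di-tert-butyl dicarbonate, CC(C)(C)OC(=O)OC(=O)OC(C)(C)C
Why: Carbonate formation (O-acylation of a primary allylic alcohol) under phase-transfer conditions, the tert-butyl carbonate being chosen because its leaving group ends as tert-butanol, which cannot compete with the hindered aryloxide as an oxygen nucleophile in step 4.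

Step 4
Reactants: 4 1-[4-(tert-butyldimethylsilyloxy)-2-hydroxy-3,5-bis(3-methylbut-2-en-1-yl)phenyl]ethan-1-one; 6 tert-butyl (E)-3-(4-methoxyphenyl)prop-2-en-1-yl carbonate
Product: 8 1-[4-(tert-butyldimethylsilyloxy)-2-{[(1S)-1-(4-methoxyphenyl)prop-2-en-1-yl]oxy}-3,5-bis(3-methylbut-2-en-1-yl)phenyl]ethan-1-one, via potassium aryloxide 7 (not isolated)
Conditions: [Ir(cod)Cl]2 (2 mol%), (Sa,Sc,Sc)-phosphoramidite ligand (4 mol%, pre-activated with n-PrNH2), K3PO4 (1 equiv), 6 (1.3 equiv), THF, rt; stopped at full conversion of 4
Reagents that add atoms: none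
Why: Iridium-catalysed asymmetric allylic etherification, in which the cyclometalated iridium phosphoramidite ionises carbonate 6 to an η3-(4-methoxycinnamyl)iridium cation and aryloxide 7 attacks it outer-sphere at the aryl-substituted terminus (branched ether), the chiral ligand leaving one allyl face open and so setting the O-bearing stereocentre (later C2) as S; the ortho and para carbons of the aryloxide are all substituted, which leaves O-allylation as the only outlet.

Step 5
Reactants: 8 1-[4-(tert-butyldimethylsilyloxy)-2-{[(1S)-1-(4-methoxyphenyl)prop-2-en-1-yl]oxy}-3,5-bis(3-methylbut-2-en-1-yl)phenyl]ethan-1-one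
Product: 10 1-[1-(tert-butyldimethylsilyloxy)ethenyl]-4-(tert-butyldimethylsilyloxy)-2-{[(1S)-1-(4-methoxyphenyl)prop-2-en-1-yl]oxy}-3,5-bis(3-methylbut-2-en-1-yl)benzene, via potassium enolate 9 (not isolated)
Conditions: KHMDS (1.1 equiv), THF, −78 °C; TBSCl (1.3 equiv), DMPU, −78 → 0 °C; NaHCO3 work-up, Et3N-deactivated silica
Reagents that add atoms: tert-butyldimethylsilyl chloride, CC(C)(C)[Si](C)(C)Cl
Why: Kinetic enolisation of the only readily enolisable position (the acetyl methyl group, far more acidic than the ether C–H) followed by O-silylation of the potassium enolate (silyl enol ether formation), a base-first protocol being chosen so that the ionisable 1-arylallyl aryl ether never meets a free silyl triflate and the stereocentre is left untouched.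

Step 6
Reactants: 10 1-[1-(tert-butyldimethylsilyloxy)ethenyl]-4-(tert-butyldimethylsilyloxy)-2-{[(1S)-1-(4-methoxyphenyl)prop-2-en-1-yl]oxy}-3,5-bis(3-methylbut-2-en-1-yl)benzene
Product: 11 (2S)-4,7-bis(tert-butyldimethylsilyloxy)-2-(4-methoxyphenyl)-6,8-bis(3-methylbut-2-en-1-yl)-2H-chromene
Conditions: (H2IMes)(PCy3)Cl2Ru=CHPh (second-generation ruthenium benzylidene, 5–10 mol% in two portions), degassed PhMe (5 mM), 60 °C, Ar sparge, dark; basic alumina filtration; used at once
Reagents that add atoms: none
Why: The benzylidene should initiate on the only monosubstituted alkene, the vinyl group on C2, to give a ruthenium alkylidene at C3, which adds across the 1,1-disubstituted siloxyvinyl group on C4a (C3 to C4, Ru to the CH2 terminus); the ruthenacyclobutane then cycloreverts to the C3=C4 bond and Ru=CH2, which leaves as ethylene. The closest known reaction type is ring-closing olefin metathesis of aryl ketone silyl enol ethers to cyclic silyl enol ethers, and of allyl 2-vinylaryl ethers to 2H-chromenes, with second-generation ruthenium carbenes. The pyran ring (O1–C2–C3–C4–C4a–C8a) is closed as a six-membered ring by this metathesis, with O1, C8a and C4a already held by the arene, so C4 leaves the step at the ketone oxidation level. No stereocentre is formed and none of the four bonds to C2 is broken, so the S configuration from step 4 is carried through. The selectivity needed is six-membered closure onto the enol ether over seven-membered closure of the same alkylidene onto the C8 prenyl alkene (loss of isobutene) and over intermolecular metathesis; it rests on the shorter tether and smaller ring, on the lower reactivity of the trisubstituted prenyl alkenes and on 5 mM dilution, and because this is a preference and not a certainty the temperature is held at 60 °C and the reaction stopped once 10 is consumed. Both ortho carbons and the para carbon of the aryl ether are substituted, so a thermal aromatic Claisen shift has no productive outlet.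

Step 7
Reactants: 11 (2S)-4,7-bis(tert-butyldimethylsilyloxy)-2-(4-methoxyphenyl)-6,8-bis(3-methylbut-2-en-1-yl)-2H-chromene
Product: 12 (2S)-7-hydroxy-2-(4-methoxyphenyl)-6,8-bis(3-methylbut-2-en-1-yl)-2,3-dihydro-4H-chromen-4-one (the target flavanone)
Conditions: TBAF (2.5 equiv), AcOH (3 equiv), THF, 0 °C; pH 7 phosphate quench
Reagents that add atoms: none
Why: Fluoride-induced desilylation of the aryl silyl ether and the silyl enol ether, the enol(ate) being protonated at C3 by acetic acid to give the C4 ketone, while the acetic acid buffer keeps phenoxide and enolate concentrations negligible and so should prevent the base-induced retro-oxa-Michael opening to the 2'-hydroxychalcone that would racemise C2.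

**Compound list**

1 | 2,4-dihydroxyacetophenone | CC(=O)c1ccc(O)cc1O | starting material
2 | prenyl bromide (1-bromo-3-methylbut-2-ene) | CC(C)=CCBr | starting material
3 | 1-[2,4-dihydroxy-3,5-bis(3-methylbut-2-en-1-yl)phenyl]ethan-1-one | CC(=O)c1cc(CC=C(C)C)c(O)c(CC=C(C)C)c1O | intermediate
4 | 1-[4-(tert-butyldimethylsilyloxy)-2-hydroxy-3,5-bis(3-methylbut-2-en-1-yl)phenyl]ethan-1-one | CC(=O)c1cc(CC=C(C)C)c(O[Si](C)(C)C(C)(C)C)c(CC=C(C)C)c1O | intermediate
5 | (E)-4-methoxycinnamyl alcohol | COc1ccc(/C=C/CO)cc1 | starting material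
6 | tert-butyl (E)-3-(4-methoxyphenyl)prop-2-en-1-yl carbonate | COc1ccc(/C=C/COC(=O)OC(C)(C)C)cc1 | intermediate
7 | potassium 2-acetyl-5-(tert-butyldimethylsilyloxy)-4,6-bis(3-methylbut-2-en-1-yl)phenolate (aryloxide of 4, not isolated) | CC(=O)c1cc(CC=C(C)C)c(O[Si](C)(C)C(C)(C)C)c(CC=C(C)C)c1[O-].[K+] | intermediate
8 | 1-[4-(tert-butyldimethylsilyloxy)-2-{[(1S)-1-(4-methoxyphenyl)prop-2-en-1-yl]oxy}-3,5-bis(3-methylbut-2-en-1-yl)phenyl]ethan-1-one | COc1ccc([C@H](C=C)Oc2c(CC=C(C)C)c(O[Si](C)(C)C(C)(C)C)c(CC=C(C)C)cc2C(C)=O)cc1 | intermediate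
9 | potassium enolate of 8 (potassium 1-arylethen-1-olate, not isolated) | COc1ccc([C@H](C=C)Oc2c(CC=C(C)C)c(O[Si](C)(C)C(C)(C)C)c(CC=C(C)C)cc2C(=C)[O-])cc1.[K+] | intermediate
10 | 1-[1-(tert-butyldimethylsilyloxy)ethenyl]-4-(tert-butyldimethylsilyloxy)-2-{[(1S)-1-(4-methoxyphenyl)prop-2-en-1-yl]oxy}-3,5-bis(3-methylbut-2-en-1-yl)benzene | COc1ccc([C@H](C=C)Oc2c(CC=C(C)C)c(O[Si](C)(C)C(C)(C)C)c(CC=C(C)C)cc2C(=C)O[Si](C)(C)C(C)(C)C)cc1 | intermediate
11 | (2S)-4,7-bis(tert-butyldimethylsilyloxy)-2-(4-methoxyphenyl)-6,8-bis(3-methylbut-2-en-1-yl)-2H-chromene | COc1ccc([C@@H]2C=C(O[Si](C)(C)C(C)(C)C)c3cc(CC=C(C)C)c(O[Si](C)(C)C(C)(C)C)c(CC=C(C)C)c3O2)cc1 | intermediate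
12 | (2S)-7-hydroxy-2-(4-methoxyphenyl)-6,8-bis(3-methylbut-2-en-1-yl)-2,3-dihydro-4H-chromen-4-one (the target flavanone) | COc1ccc([C@@H]2CC(=O)c3cc(CC=C(C)C)c(O)c(CC=C(C)C)c3O2)cc1 | target

**Step count**

Total steps: 7. Longest linear sequence: 6 (steps 1, 2, 4, 5, 6, 7 from 2,4-dihydroxyacetophenone).

**Steps most likely to fail**

Step 6 (ring-closing metathesis). The alkylidene formed at the vinyl group may close the seven-membered ring onto the C8 prenyl alkene with loss of isobutene instead of the six-membered ring onto the enol ether. It may also be parked as an unreactive siloxy-substituted carbene, so that turnover stops. Ruthenium hydride isomerisation of the allyl ether and thermal electrocyclic opening of the 2H-chromene (erosion of enantiopurity) are further drains. The fallback sets out from phenol 4 and comes back at target 12; it abandons the metathesis and builds ring C before the C2 aryl group is attached. Condensation of 4 with N,N-dimethylformamide dimethyl acetal (PhMe, 90 °C) should give the enaminone F1. Treatment with TsOH·H2O in CH2Cl2 should cyclise it, with loss of dimethylamine, to the 7-silyloxy-6,8-diprenylchromone F2. Rhodium(I)-catalysed asymmetric 1,4-addition of 4-methoxyphenylboronic acid (electron-poor chiral biaryl bisphosphine, antipode chosen for the 2S series, PhMe/H2O, rt) should then give the 7-O-silyl (2S)-flavanone F3. The buffered fluoride of step 7 converts F3 to 12.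

Step 4 (iridium allylic etherification). The chelated, doubly ortho-substituted aryloxide may attack the allyliridium intermediate slowly, and the metal may re-ionise the product ether, which carries a good leaving group on a p-methoxy-stabilised allyl unit. Both lead to loss of branched selectivity and of enantiopurity. The fallback sets out from phenol 4 and comes back at ether 8; it makes the O–C bond by SN2 inversion at a saturated carbinol and unveils the vinyl group afterwards. Commercial 3-chloro-1-(4-methoxyphenyl)propan-1-one is reduced with the (S)-oxazaborolidine/BH3·SMe2 system (CBS reduction) to (R)-3-chloro-1-(4-methoxyphenyl)propan-1-ol F4. Mitsunobu coupling of F4 with 4 (PPh3, DIAD, PhMe, 0 °C) should invert the carbinol carbon and give the (S)-3-chloropropyl aryl ether F5. Chloride displacement with phenylselenide (PhSeSePh/NaBH4 pre-mixed, EtOH–THF) gives the phenyl selenide F6. Oxidation with H2O2/pyridine and selenoxide syn-elimination at rt should give 8.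

Step 1 (double C-prenylation). Alkylation may scatter over O-prenylation, mono-C-prenylation at C3 or C5 and geminal dialkylation at C3, so that little of the 3,5-di-C-prenyl ketone is isolated. The fallback sets out from 1 and comes back at 3; it fixes both positions by halogenation and cross-coupling. Double iodination (I2/HIO3, EtOH–H2O) should give 2,4-dihydroxy-3,5-diiodoacetophenone F7. Protection with MOMCl/NaH (DMF) gives the bis(methoxymethyl) ether F8. Double Stille coupling with tributyl(3-methylbut-2-en-1-yl)stannane (Pd(PPh3)4, DMF, 90 °C) should give the 3,5-diprenyl bis(methoxymethyl) ether F9. Methanolic HCl at rt then returns 3.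

**Further compounds**

F1 | step 6 | (E)-1-[4-(tert-butyldimethylsilyloxy)-2-hydroxy-3,5-bis(3-methylbut-2-en-1-yl)phenyl]-3-(dimethylamino)prop-2-en-1-one | CN(C)/C=C/C(=O)c1cc(CC=C(C)C)c(O[Si](C)(C)C(C)(C)C)c(CC=C(C)C)c1O
F2 | step 6 | 7-(tert-butyldimethylsilyloxy)-6,8-bis(3-methylbut-2-en-1-yl)-4H-chromen-4-one | O=c1ccoc2c(CC=C(C)C)c(O[Si](C)(C)C(C)(C)C)c(CC=C(C)C)cc12
F3 | step 6 | (2S)-7-(tert-butyldimethylsilyloxy)-2-(4-methoxyphenyl)-6,8-bis(3-methylbut-2-en-1-yl)-2,3-dihydro-4H-chromen-4-one | COc1ccc([C@@H]2CC(=O)c3cc(CC=C(C)C)c(O[Si](C)(C)C(C)(C)C)c(CC=C(C)C)c3O2)cc1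
F4 | step 4 | (R)-3-chloro-1-(4-methoxyphenyl)propan-1-ol | COc1ccc([C@H](O)CCCl)cc1
F5 | step 4 | 1-[4-(tert-butyldimethylsilyloxy)-2-{[(1S)-3-chloro-1-(4-methoxyphenyl)propyl]oxy}-3,5-bis(3-methylbut-2-en-1-yl)phenyl]ethan-1-one | COc1ccc([C@H](CCCl)Oc2c(CC=C(C)C)c(O[Si](C)(C)C(C)(C)C)c(CC=C(C)C)cc2C(C)=O)cc1
F6 | step 4 | 1-[4-(tert-butyldimethylsilyloxy)-2-{[(1S)-1-(4-methoxyphenyl)-3-(phenylselanyl)propyl]oxy}-3,5-bis(3-methylbut-2-en-1-yl)phenyl]ethan-1-one | COc1ccc([C@H](CC[Se]c2ccccc2)Oc3c(CC=C(C)C)c(O[Si](C)(C)C(C)(C)C)c(CC=C(C)C)cc3C(C)=O)cc1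
F7 | step 1 | 1-(2,4-dihydroxy-3,5-diiodophenyl)ethan-1-one | CC(=O)c1cc(I)c(O)c(I)c1O
F8 | step 1 | 1-[3,5-diiodo-2,4-bis(methoxymethoxy)phenyl]ethan-1-one | CC(=O)c1cc(I)c(OCOC)c(I)c1OCOC
F9 | step 1 | 1-[2,4-bis(methoxymethoxy)-3,5-bis(3-methylbut-2-en-1-yl)phenyl]ethan-1-one | CC(=O)c1cc(CC=C(C)C)c(OCOC)c(CC=C(C)C)c1OCOC
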